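| flask | Z | remark | time |
|---|---|---|---|
| eta | 1 M | the very flask that is asked about, followed so far |  |
| alpha | 0.67 M | run made earlier |  |
| flask | 1.0 M |  | 30 h |

| run | time / h | G / % |
|---|---|---|
| eta | 0.250 | 55.1 |
| eta | 0.500 | 76.3 |
| eta | 1.33 | 80.8 |
| eta | 4.00 | 54.9 |
| eta | 10.0 | 30.7 |
| alpha | 0.250 | 59.4 |
| alpha | 0.667 | 82.2 |
| alpha | 1.50 | 79.2 |
| alpha | 4.00 | 55.5 |
| alpha | 12.0 | 28.1 |

(readings scatter by 0.3 percentage points)

- time, not beyond 30 h, at which the flask holds most G
- the amount of G, in percent of the Z charged, at that time
- the first time at which G reaches 42 %, in the same percent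

- Over time G in the eta run, which is the asked flask followed so far, climbs and then falls, and two numbers in that fall don't go together: G sinks at 0.145 h⁻¹ between 1.33 h and 4.00 h, yet at 0.0969 h⁻¹ between 4.00 h and 10.0 h, whereas a first-order loss to zero keeps one rate.
- I clear this up by comparing the slopes of those two stretches, because a level that G approaches drops out of a slope, and their ratio gives 0.202 h⁻¹, a rough reading that makes 3.42 h the turnover time of G, the time in which G's distance from its rest level halves.
- The alpha run, at 0.67 M, reads 3.57 h by the same reckoning, close to the eta value although [Z] at the start differs.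
- The asked flask, with [Z] at 1.0 M at the start, gets 8.76 turnovers in 30 h, which leaves 0.231 % of that distance, so I look for the highest G early, between 0.500 h and 1.33 h, within one turnover; that peak is the kinetic side of kinetic against thermodynamic control.
- The forecast puts the peak at 0.9 h (0.75 h to 1.1 h) with 83 % (81.8 % to 84.5 %) and the asked level at 0.165 h (0.145 h to 0.19 h), and it says the slowing fall “points to a reversible loss”.
- The asked flask gives 0.903 h, 83.3 % and 0.160 h, each inside the forecast's range.

    Z → G (k = 0.125 min⁻¹)
    Z ⇌ J (K = 0.573, k = 0.0220 min⁻¹)
    2 Z ⇌ Q (K = 1.60 M⁻¹, k = 0.368 M⁻¹ min⁻¹)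
    G ⇌ L (K = 3.40, k = 0.00305 min⁻¹)

- The half-life of G by its forward passing into L is 3.8 h, shorter than the 30 h allowed, and the slowest mode of the whole asked flask has a half-life of 2.93 h, while that flask holds G 22.8 % and L 77.2 % at 30.0 h and G 22.7 % at 300 h. Counted by that mode's half-life, the asked flask has 10.2 halvings behind it at 30 h and 4.10 at 12 h, where it holds G 27.6 %, while my rough turnover time of 3.42 h, read off the eta run, counts fewer, 8.76 at 30 h. The neighbour charged with 1.7 M holds G 22.8 % at its end.

The earlier runs and the new flask come from a simulation with constants of no real substance, and the scatter is random.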